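**Assumptions (one line each)**
- (S)-3-Methylcyclopentanone (1) is purchasable.
- The given SMILES has a trans ring fusion (H4 and H9 anti). C3-Me is trans to C4–C5, and C8 is trans to C4–C5.
- Atom labels used below: cyclopentene C1(Et)=C2–C3(Me)–C4–C9; cyclohexene C4–C5(Me)=C6–C7(Me)(dienyl)–C8(Me)(CO2H)–C9.

**Retrosynthetic overview**
1. An intramolecular Diels–Alder is avoided. The last step is ring-closing metathesis (RCM) of C5=C6, joining an isopropenyl on C4 to a vinyl on C7, so the cyclohexene is formed last.
2. The adjacent quaternary centres C7–C8 are disconnected by an Ireland–Claisen rearrangement. It joins a cyclopentenyl-propanoate silyl ketene acetal to the (E,E,E)-trienyl allylic ester; the allyl fragment becomes the vinyl group, and the trienol comes from commercial cinnamylideneacetone.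
3. The all-trans C3/C4/C9 cyclopentane comes from (R)-4-methylcyclopentenone in one operation: cuprate 1,4-addition of isopropenyl, then enolate alkylation.
4. The C1 ketone becomes the C1(Et)=C2 alkene through its enol triflate and an Et cross-coupling. The rings are formed in the order cyclopentene, then cyclohexene.

---

**Step 1**
Reactants: 1 (S)-3-methylcyclopentanone; 2 chlorotrimethylsilane
Product: 3 (S)-trimethyl[(4-methylcyclopent-1-en-1-yl)oxy]silane
Conditions: LDA, TMSCl, THF, –78 °C
Reagents that add atoms: TMSCl, C[Si](C)(C)Cl
Why: Kinetic deprotonation at the CH2 remote from the methyl group gives the less hindered silyl enol ether (enolate trapping). The C–Me stereocentre is untouched. I assume a regioisomer mixture of about 3:1, carried on and removed after Step 2.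

**Step 2**
Reactants: 3
Product: 4 (R)-4-methylcyclopent-2-en-1-one
Conditions: Pd(OAc)2 (1 equiv), MeCN, rt
Reagents that add atoms: none
Why: Saegusa–Ito oxidation puts the new alkene between the old C4 and C5, giving the γ-methyl enone (the descriptor changes from S to R through CIP priorities only). The minor 3-methylcyclopent-2-enone is separated by chromatography.

**Step 3**
Reactants: 4; 5 isopropenylmagnesium bromide; 6 methyl bromoacetate
Product: 7 methyl 2-[(1R,4R,5S)-4-methyl-2-oxo-5-(prop-1-en-2-yl)cyclopentyl]acetate (all-trans)
Conditions: 5 (1.5 equiv), CuBr·SMe2 (20 mol%), THF, –40 °C; then HMPA, 6 (3 equiv), –78 → 0 °C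
Reagents that add atoms: isopropenylMgBr, C=C(C)[Mg]Br; methyl bromoacetate, COC(=O)CBr
Why: Cu-catalysed conjugate addition followed by enolate alkylation. The isopropenyl group adds anti to the 4-Me, which sets C4 trans to C3. The regiospecific enolate is then alkylated anti to the new β-substituent, which sets C9 trans to C4. C9 is α to the ketone, so it equilibrates to the trans isomer if needed.

**Step 4**
Reactants: 7; 8 N-phenylbis(trifluoromethanesulfonimide)
Product: 9 methyl 2-[4-methyl-5-(prop-1-en-2-yl)-2-(triflyloxy)cyclopent-2-en-1-yl]acetate, ring stereocentres as in 7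
Conditions: LDA, THF, –78 °C; then PhNTf2, –78 → 0 °C
Reagents that add atoms: PhNTf2, O=S(=O)(C(F)(F)F)N(c1ccccc1)S(=O)(=O)C(F)(F)F
Why: Kinetic enolisation at the unhindered C2H2 (not the tertiary C9–H), then O-triflation, gives the C1=C2 enol triflate. The stereocentres are untouched at –78 °C, and the ketone is more acidic than the ester.

**Step 5**
Reactants: 9; 10 diethylzinc
Product: 11 methyl 2-[2-ethyl-4-methyl-5-(prop-1-en-2-yl)cyclopent-2-en-1-yl]acetate, same ring stereochemistry
Conditions: Et2Zn (2 equiv), Pd(PPh3)4 (5 mol%), LiCl, THF, 50 °C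
Reagents that add atoms: Et2Zn, CC[Zn]CC
Why: Negishi coupling installs the C1 ethyl group and keeps the C1=C2 alkene position. The ester and isopropenyl group are inert to organozinc.

**Step 6**
Reactants: 11; 12 iodomethane
Product: 13 methyl 2-[2-ethyl-4-methyl-5-(prop-1-en-2-yl)cyclopent-2-en-1-yl]propanoate (C8 epimer mixture)
Conditions: LDA, THF, –78 °C; then MeI, –78 → 0 °C
Reagents that add atoms: MeI, CI
Why: Ester enolate α-methylation installs the C8 methyl. The C8 configuration is irrelevant because C8 is planarised in Step 11.

**Step 7**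
Reactants: 13
Product: 14 2-[2-ethyl-4-methyl-5-(prop-1-en-2-yl)cyclopent-2-en-1-yl]propanoic acid (C8 epimer mixture)
Conditions: LiOH·H2O, THF/MeOH/H2O, 60 °C; then 1 M HCl
Reagents that add atoms: LiOH/water, [Li]O and O (adds OH)
Why: Saponification of an unhindered methyl ester. C9, C4 and C3 carry no α-carbonyl acidity, so they are not scrambled.

**Step 8**
Reactants: 15 cinnamylideneacetone [(3E,5E)-6-phenylhexa-3,5-dien-2-one]; 16 triethyl phosphonoacetate
Product: 17 ethyl (2E,4E,6E)-3-methyl-7-phenylhepta-2,4,6-trienoate
Conditions: NaH, THF, 0 °C → rt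
Reagents that add atoms: triethyl phosphonoacetate, CCOP(=O)(OCC)CC(=O)OCC
Why: Horner–Wadsworth–Emmons olefination of a methyl ketone is E-selective, with the dienyl group trans to CO2Et. I assume about 5:1 E:Z, separable by chromatography; the diene geometry is retained from 15.

**Step 9**
Reactants: 17
Product: 18 (2E,4E,6E)-3-methyl-7-phenylhepta-2,4,6-trien-1-ol
Conditions: DIBAL-H (2.5 equiv), CH2Cl2, –78 °C
Reagents that add atoms: none
Why: Ester-to-alcohol reduction leaves the conjugated triene intact. The product is the (E)-allylic alcohol needed for the chair Claisen transition state.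

**Step 10**
Reactants: 14; 18
Product: 19 (2E,4E,6E)-3-methyl-7-phenylhepta-2,4,6-trien-1-yl 2-[2-ethyl-4-methyl-5-(prop-1-en-2-yl)cyclopent-2-en-1-yl]propanoate (C8 epimer mixture)
Conditions: EDC·HCl, DMAP, iPr2NEt, CH2Cl2, 0 °C → rt
Reagents that add atoms: none
Why: Steglich esterification is neutral, so the acid-sensitive dienyl allylic alcohol survives. No new stereocentre is formed.

**Step 11**
Reactants: 19; 20 tert-butyldimethylsilyl chloride
Product: 21 (2?)-2-[2-ethyl-4-methyl-5-(prop-1-en-2-yl)cyclopent-2-en-1-yl]-2,3-dimethyl-3-[(1E,3E)-4-phenylbuta-1,3-dien-1-yl]pent-4-enoic acid (C7, C8 as in the target, C3/C4/C9 as in 11)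
Conditions: LDA (2.5 equiv), THF, –78 °C; then TBSCl (3 equiv), –78 °C → rt → 66 °C, 16 h; then aqueous HCl workup
Reagents that add atoms: TBSCl, CC(C)(C)[Si](C)(C)Cl (transient silyl ester, removed by the aqueous acid workup, which adds O and H)
Why: Ireland–Claisen rearrangement forges the C7–C8 vicinal quaternary pair. LDA/THF without HMPA gives the silyl ketene acetal with Me cis to the O-allyl group and C9 trans. Through the chair transition state with the (E)-trienyl allylic ester, Me(C8) and Me(C7) are both axial and C9 and the dienyl group are both equatorial. This is the relative configuration of the target at C7/C8. The allyl CH2=CH unit becomes the C7 vinyl (C6). C9 controls the ketene-acetal face through A(1,3) strain with H9 in the alkene plane, and I assume a dr of at least 3:1. The minor diastereomer is removed by chromatography.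

**Step 12**
Reactants: 21
Product: 22 22-nor-zyggomphic acid B (target)
Conditions: Hoveyda–Grubbs II (10 mol%), toluene (2 mM), 80 °C, N2 sweep to remove ethylene
Reagents that add atoms: none
Why: RCM of the unhindered vinyl group on C7 with the isopropenyl on C4 forms the trisubstituted C5=C6 cyclohexene and releases ethylene. The terminal vinyl is far more reactive than the conjugated 1,2-disubstituted diene. No stereocentre is touched.

---

**Compound list**

| # | Name | SMILES | Role |
|---|---|---|---|
| 1 | (S)-3-methylcyclopentan-1-one | C[C@@H]1CC(=O)CC1 | starting material |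
| 2 | chlorotrimethylsilane | C[Si](C)(C)Cl | starting material |
| 3 | (S)-trimethyl[(4-methylcyclopent-1-en-1-yl)oxy]silane | C[C@@H]1CC(O[Si](C)(C)C)=CC1 | intermediate |
| 4 | (R)-4-methylcyclopent-2-en-1-one | C[C@@H]1CC(=O)C=C1 | intermediate |
| 5 | isopropenylmagnesium bromide | C=C(C)[Mg]Br | starting material |
| 6 | methyl bromoacetate | COC(=O)CBr | starting material |
| 7 | methyl 2-[(1R,4R,5S)-4-methyl-2-oxo-5-(prop-1-en-2-yl)cyclopentyl]acetate | C[C@@H]1CC(=O)[C@H](CC(=O)OC)[C@H]1C(C)=C | intermediate |
| 8 | N-phenylbis(trifluoromethanesulfonimide) | O=S(=O)(C(F)(F)F)N(c1ccccc1)S(=O)(=O)C(F)(F)F | starting material |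
| 9 | enol triflate of 7 (all-trans ring) | C[C@@H]1C=C(OS(=O)(=O)C(F)(F)F)[C@H](CC(=O)OC)[C@H]1C(C)=C | intermediate |
| 10 | diethylzinc | CC[Zn]CC | starting material |
| 11 | methyl 2-[2-ethyl-4-methyl-5-(prop-1-en-2-yl)cyclopent-2-en-1-yl]acetate | C[C@@H]1C=C(CC)[C@H](CC(=O)OC)[C@H]1C(C)=C | intermediate |
| 12 | iodomethane | CI | starting material |
| 13 | methyl propanoate analogue of 11 (C8 epimers) | C[C@@H]1C=C(CC)[C@H](C(C)C(=O)OC)[C@H]1C(C)=C | intermediate |
| 14 | propanoic acid analogue (C8 epimers) | C[C@@H]1C=C(CC)[C@H](C(C)C(=O)O)[C@H]1C(C)=C | intermediate |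
| 15 | cinnamylideneacetone | CC(=O)/C=C/C=C/c1ccccc1 | starting material |
| 16 | triethyl phosphonoacetate | CCOP(=O)(OCC)CC(=O)OCC | starting material |
| 17 | ethyl (2E,4E,6E)-3-methyl-7-phenylhepta-2,4,6-trienoate | CCOC(=O)/C=C(C)/C=C/C=C/c1ccccc1 | intermediate |
| 18 | (2E,4E,6E)-3-methyl-7-phenylhepta-2,4,6-trien-1-ol | OC/C=C(C)/C=C/C=C/c1ccccc1 | intermediate |
| 19 | trienyl ester of 14 (C8 epimers) | C[C@@H]1C=C(CC)[C@H](C(C)C(=O)OC/C=C(C)/C=C/C=C/c2ccccc2)[C@H]1C(C)=C | intermediate |
| 20 | tert-butyldimethylsilyl chloride | CC(C)(C)[Si](C)(C)Cl | starting material |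
| 21 | Claisen acid (named in Step 11) | C[C@@H]1C=C(CC)[C@H]([C@@](C)(C(=O)O)[C@](C)(C=C)/C=C/C=C/c2ccccc2)[C@H]1C(C)=C | intermediate |
| 22 | 22-nor-zyggomphic acid B | CCC1=C[C@@H](C)[C@@H]2C(C)=C[C@](C)(/C=C/C=C/c3ccccc3)[C@](C)(C(=O)O)[C@@H]12 | target |

---

**Totals**
- Total steps: 12.
- Longest linear sequence: 10 steps (Steps 1, 2, 3, 4, 5, 6, 7, 10, 11, 12).

**Three steps most likely to fail**
1. **Step 11 (Ireland–Claisen).** It forms a quaternary–quaternary bond, loses triene conjugation in the transition state, and depends on C9 for facial selectivity. Fallback (different approach): close the cyclohexane by an intramolecular Mukaiyama–Michael of the C8 silyl ketene acetal onto a C4-tethered dienone, then convert the C5 ketone to the C5-methyl alkene by enol triflate and Me coupling.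
2. **Step 12 (RCM).** It is hindered, forms a trans-fused ring next to quaternary centres, and the free acid and the diene may interfere. Fallback (different approach): use (2E,4E)-5-iodo-3-methylpenta-2,4-dien-1-ol in Step 10 and carry it through the Claisen. The vinyl/isopropenyl RCM then runs without the diene, and a late Suzuki coupling with (E)-styrylboronic acid installs the phenylbutadienyl group.
3. **Step 3 (one-pot 1,4-addition/alkylation with methyl bromoacetate).** Magnesium-enolate alkylation may be sluggish or give O-alkylation. Fallback (different approach): add isopropenyl cuprate to 2-(methoxycarbonylmethyl)-4-methylcyclopent-2-enone, which is anti to the 4-Me, and set C9 trans by thermodynamic protonation and epimerisation α to the ketone.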